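Start in a one-step world, where target and starting material simply meet to give side product, and follow the fraction of target left.

| flask | starting material | reagent | temperature | remark | time |
|---|---|---|---|---|---|
| west | 20 mM | 0.50 equiv | 10 °C | run made earlier |  |
| north-east | 20 mM | 0.25 equiv | 25 °C | run made earlier |  |
| east | 20 mM | 1 equiv | 10 °C | run made earlier |  |
| south-west | 10 mM | 0.50 equiv | 25 °C | run made earlier |  |
| delta | 20 mM | 0.500 equiv (fed, over 4.0 d) |  | the addition at −15 °C, then warmed to 25 °C; the feed brings no volume worth counting | 5.0 d |
| beta | 20 mM (fed, over 4.0 d) | 0.500 equiv | 25 °C | all else is in the flask from the start; the feed brings no volume worth counting | 5.0 d |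
| epsilon | 20 mM | 0.500 equiv (fed, over 4.0 d) | 25 °C | all else is in the flask from the start; the feed brings no volume worth counting | 5.0 d |
| alpha | 20 mM | 0.500 equiv |  | everything together at the start at −15 °C, warmed to 25 °C at 4.0 d | 5.0 d |

| run | time / d | side product / % | target / % |
|---|---|---|---|
| west | 2.50 | 27.0 | 35.0 |
| west | 5.00 | 44.1 | 28.3 |
| west | 8.00 | 56.3 | 21.5 |
| west | 10.0 | 61.8 | 18.9 |
| north-east | 1.04 | 27.1 | 11.2 |
| north-east | 2.08 | 39.4 | 5.6 |
| north-east | 3.00 | 44.0 | 2.8 |
| north-east | 4.00 | 46.3 | 1.7 |
| east | 0.625 | 7.3 | 38.1 |
| east | 1.67 | 19.5 | 48.1 |
| east | 4.00 | 35.8 | 49.2 |
| east | 8.00 | 48.3 | 46.1 |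
| south-west | 1.04 | 17.0 | 27.5 |
| south-west | 2.08 | 33.8 | 28.1 |
| south-west | 3.00 | 44.0 | 25.1 |
| south-west | 4.00 | 52.4 | 22.4 |

(readings scatter by 0.3 percentage points)

1. the flask that comes out highest in amount of side product, in percent of the starting material charged; "all alike" if 1.5 percentage points covers them all (delta / beta / epsilon / alpha / all alike)
2. amount of side product at the end, in percent of the starting material charged, delta
3. amount of side product at the end, in percent of the starting material charged, beta
4. amount of side product at the end, in percent of the starting material charged, epsilon
5. amount of side product at the end, in percent of the starting material charged, alpha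

- percentages count the starting material that a species holds: one side product counts as two

Read that step from the north-east run. By 1.04 d, target plus half the side product stands at 24.8% of the charge, against 0.25 equiv of reagent, so take the reagent as used up. From then to 4.00 d, target falls from 11.2% to 1.7% while [starting material] averages 11.4 mM, a pseudo-first-order decay of 0.637 /d.

Delta, beta, epsilon and alpha each carry 0.500 equiv, so a finished first step leaves [target] and [starting material] equal at 10.0 mM, and they then fall together. Scaled to that partner, the decay becomes 0.560 /d. The rate now follows [target] squared, so the reciprocal of [target] climbs steadily, and the fraction left is one over one plus the number below. Each target lost takes a starting material with it, so the fraction lost is the side product, in percent of the charge.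

A feed over 4.0 d leaves the average target 3.00 d at 25 °C, so epsilon and beta reach 1.68. This product of daily decay and standing days is the meeting number, and it gives 62.7% side product. Counting the days at −15 °C as nil, which is my assumption, delta and alpha get 0.560, hence 35.9%.

One number cannot be enough, since epsilon and beta share it. Epsilon holds its whole 20 mM of starting material from the start, so its earliest target meets [starting material] above the 10.0 mM assumed, and on that ground put epsilon highest.

The forecast also says epsilon, with 37% for delta, 57% for beta, 62% for epsilon and 37% for alpha, reached by “Stepping by hand”; its beta stands below my figure.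

The flasks give epsilon highest: delta 37.8%, beta 56.4%, epsilon 64.9%, alpha 38.9%.

    starting material + target → side product (k = 2.58 /M/h, Ea = 61.0 kJ/mol)
    starting material + reagent → target, rate k2*[starting material]^2*[reagent]^0.5 (k = 49.5 /M^1.5/h, Ea = 43.0 kJ/mol)
    (constants at 25 °C)

Now raise epsilon's starting material to 34 mM, with the equivalents held. The meeting number grows with the charge to 2.86, which reckons 74.1% side product. That neighbouring flask ends with 11.6% target and 74.8% side product.

The numbers in the tables are calculated for substances that don't exist; scatter was added.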